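**Retrosynthetic overview**
1. Target 26 is a 22-membered meta,para-cyclophane. Resorcinol ring A (1,3-bridged) and trioxygenated ring B (1,4-bridged through its central oxygen) are joined by one diaryl ether oxygen and by a C14 chain carrying the (R)-benzylic carbinol and the Z-alkene. The end game removes three MOM ethers and one TBS ether from 23.
2. Key disconnection: the bond between the alkene CH remote from the carbinol and the adjacent chain CH2 (the first of the five CH2 groups leading to ring A). This opens the macrocycle to ene–yne 21, to be reclosed in one flask by double hydroboration with thexylborane (23-membered boracycle 22) and an iodine-triggered 1,2-shift with loss of boron (Zweifel-type ring contraction).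
3. Enabling feature: both atoms of that bond are unbranched chain carbons (=CH– and –CH2–) of a cis-disubstituted alkene. These are the terminal carbons that anti-Markovnikov hydroboration of a 1-alkyne and a 1-alkene joins to one boron atom, and cis is the geometry the sequence delivers. The large ring, hinged at the ring A–O–ring B ether, is strain-free and tolerates the one-atom-larger boracycle.
4. 21 comes from Weinreb amide 12 and Grignard reagent 17 (ketone 18, then CBS reduction to set (R)). 12 comes from Ullmann coupling of ring B bromide 2 with ring A phenol 10, made from 3-bromo-5-iodophenol by Negishi alkylation and bromine-to-hydroxyl exchange.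
5. Ring order: rings A and B are bought. The only ring made is the macrocycle, closed in step 12 first as boracycle 22 and then contracted to carbocycle 23.

Key step: step 12

Remark: the carbinol centre of the target is (R) by CIP (OH > aryl > chain CH2 > H), and building blocks 1, 3, 5, 13 and 14 are taken as catalogue chemicals.

**Step 1**
Reactants: 1 methyl 4-bromo-3,5-dihydroxybenzoate
Product: 2 methyl 4-bromo-3,5-bis(methoxymethoxy)benzoate
Conditions: MOMCl, i-Pr2NEt, CH2Cl2, 0 °C → rt
Reagents that add atoms: chloromethyl methyl ether (MOMCl), COCCl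
Why: Base-mediated O-alkylation of both phenols (MOM acetal formation) leaves the ester and the aryl bromide untouched and masks the phenols for all later basic, organometallic and borane steps.

**Step 2**
Reactants: 3 3-bromo-5-iodophenol
Product: 4 1-bromo-3-iodo-5-(methoxymethoxy)benzene
Conditions: MOMCl, i-Pr2NEt, CH2Cl2, 0 °C → rt
Reagents that add atoms: chloromethyl methyl ether (MOMCl), COCCl
Why: The same MOM ether formation protects the single phenol while both carbon–halogen bonds are inert.

**Step 3**
Reactants: 4 1-bromo-3-iodo-5-(methoxymethoxy)benzene; 5 5-bromopent-1-ene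
Product: 7 1-bromo-3-(methoxymethoxy)-5-(pent-4-en-1-yl)benzene, via pent-4-en-1-ylzinc bromide 6 (not isolated)
Conditions: 5, Zn dust, LiCl, THF, 50 °C; then 4, PdCl2(dppf) (3 mol%), THF, rt
Reagents that add atoms: none
Why: Negishi coupling, in which zerovalent palladium inserts into the C–I bond much faster than into the C–Br bond at room temperature, so the primary alkylzinc reagent is joined at one position only and the bromide is kept for step 4.

**Step 4**
Reactants: 7 1-bromo-3-(methoxymethoxy)-5-(pent-4-en-1-yl)benzene
Product: 10 3-(methoxymethoxy)-5-(pent-4-en-1-yl)phenol, via aryllithium 8 (not isolated), via dimethyl arylboronate 9 (not isolated)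
Conditions: n-BuLi, THF, −78 °C; B(OMe)3, −78 °C → rt; then 30% H2O2, aq NaOH, 0 °C → rt
Reagents that add atoms: hydrogen peroxide, OO
Why: Bromine–lithium exchange at −78 °C (faster than ortho-lithiation next to OMOM), borate trapping and alkaline peroxide oxidation of the aryl–boron bond (1,2-aryl shift from boron to oxygen) should give the phenol, with the terminal alkene inert to alkaline H2O2.

**Step 5**
Reactants: 2 methyl 4-bromo-3,5-bis(methoxymethoxy)benzoate; 10 3-(methoxymethoxy)-5-(pent-4-en-1-yl)phenol
Product: 11 methyl 4-[3-(methoxymethoxy)-5-(pent-4-en-1-yl)phenoxy]-3,5-bis(methoxymethoxy)benzoate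
Conditions: CuI (10 mol%), picolinic acid (20 mol%), K3PO4, DMSO, 90 °C, Ar
Reagents that add atoms: none
Why: Ullmann-type C–O coupling under monovalent copper/picolinate catalysis, in which the para ester should speed oxidative addition at the doubly ortho-alkoxylated bromide and the unhindered phenoxide of 10 is a good partner, while MOM acetals, ester and alkene tolerate anhydrous K3PO4.

**Step 6**
Reactants: 11 methyl 4-[3-(methoxymethoxy)-5-(pent-4-en-1-yl)phenoxy]-3,5-bis(methoxymethoxy)benzoate
Product: 12 N-methoxy-N-methyl-4-[3-(methoxymethoxy)-5-(pent-4-en-1-yl)phenoxy]-3,5-bis(methoxymethoxy)benzamide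
Conditions: MeNH(OMe)·HCl, i-PrMgCl, THF, −20 → 0 °C
Reagents that add atoms: N,O-dimethylhydroxylamine hydrochloride, CNOC.Cl
Why: Weinreb amide formation by attack of the chloromagnesium amide on the methyl ester at low temperature, where i-PrMgCl itself adds neither to the ester nor to the product.

**Step 7**
Reactants: 13 ethynyltrimethylsilane; 14 1,6-dibromohexane
Product: 16 (8-bromooct-1-yn-1-yl)trimethylsilane, via lithium (trimethylsilyl)acetylide 15 (not isolated)
Conditions: 13, n-BuLi, THF, −78 °C; then 14 (3 equiv), DMPU, −78 °C → rt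
Reagents that add atoms: none
Why: SN2 alkylation of a lithium acetylide by a primary bromide in a dipolar cosolvent, where the excess of dibromide should keep double alkylation low and the silyl group later shields the acidic alkyne C–H from the Grignard reagent.

**Step 8**
Reactants: 12 N-methoxy-N-methyl-4-[3-(methoxymethoxy)-5-(pent-4-en-1-yl)phenoxy]-3,5-bis(methoxymethoxy)benzamide; 16 (8-bromooct-1-yn-1-yl)trimethylsilane
Product: 18 1-{4-[3-(methoxymethoxy)-5-(pent-4-en-1-yl)phenoxy]-3,5-bis(methoxymethoxy)phenyl}-9-(trimethylsilyl)non-8-yn-1-one, via Grignard reagent 17 (not isolated)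
Conditions: 16, Mg turnings, THF, 45 °C; then 12, THF, 0 °C → rt; aq NH4Cl
Reagents that add atoms: none
Why: Weinreb ketone synthesis, in which the Grignard reagent adds once and the five-membered magnesium chelate survives until the aqueous quench, so no tertiary alcohol should form.

**Step 9**
Reactants: 18 1-{4-[3-(methoxymethoxy)-5-(pent-4-en-1-yl)phenoxy]-3,5-bis(methoxymethoxy)phenyl}-9-(trimethylsilyl)non-8-yn-1-one
Product: 19 (1R)-1-{4-[3-(methoxymethoxy)-5-(pent-4-en-1-yl)phenoxy]-3,5-bis(methoxymethoxy)phenyl}-9-(trimethylsilyl)non-8-yn-1-ol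
Conditions: (S)-2-methyl-CBS-oxazaborolidine (20 mol%), catecholborane, toluene, −78 → −40 °C; MeOH, aq NaHCO3
Reagents that add atoms: none
Why: Corey–Bakshi–Shibata reduction, in which the ketone binds the catalyst boron with the aryl group away from the B-methyl group and hydride is delivered to the Si face, so the (S)-catalyst should give the (R)-carbinol as with other aryl n-alkyl ketones, while catecholborane at low temperature leaves the terminal alkene and the silylalkyne alone.

**Step 10**
Reactants: 19 (1R)-1-{4-[3-(methoxymethoxy)-5-(pent-4-en-1-yl)phenoxy]-3,5-bis(methoxymethoxy)phenyl}-9-(trimethylsilyl)non-8-yn-1-ol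
Product: 20 tert-butyldimethylsilyl ether of 19 (1R)
Conditions: TBSCl, imidazole, DMF, rt
Reagents that add atoms: tert-butyldimethylsilyl chloride, CC(C)(C)[Si](C)(C)Cl
Why: Imidazole-promoted silylation of the only free hydroxyl removes the one O–H that would consume B–H in step 12 and makes the benzylic oxygen a poorer leaving group.

**Step 11**
Reactants: 20 tert-butyldimethylsilyl ether of 19
Product: 21 (1R)-1-{4-[3-(methoxymethoxy)-5-(pent-4-en-1-yl)phenoxy]-3,5-bis(methoxymethoxy)phenyl}non-8-yn-1-ol tert-butyldimethylsilyl ether (ene–yne)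
Conditions: K2CO3, MeOH/THF, rt
Reagents that add atoms: none
Why: Methoxide-mediated protodesilylation of the C(sp)–Si bond frees the terminal alkyne, while the alkyl TBS ether and the aryl MOM acetals are stable to K2CO3/MeOH.

**Step 12**
Reactants: 21 ene–yne
Product: 23 tris(methoxymethyl) ether and TBS ether of target 26 (protected 22-membered Z-macrocycle), via B-thexyl boracycle 22 (not isolated)
Conditions: ThxBH2 (1.05 equiv, from BH3·THF and 2,3-dimethylbut-2-ene, THF, 0 °C) added slowly to 21 (2 mM, THF), 0 °C → rt; concentrate under Ar; NaOMe/MeOH (3 equiv), −78 °C; I2 (1.2 equiv), THF, −78 → 0 °C; aq Na2S2O3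
Reagents that add atoms: none
Why: Proposed new method: thexylborane should deliver its two B–H bonds anti-Markovnikov to the terminal alkene and, with syn addition, to the terminal alkyne of 21 (in either order), so that one boron atom ties the chain ends into the 23-membered B-thexyl (E)-alkenyl(alkyl)borane 22; methoxide then forms the borate, I2 attacks the alkenyl π-bond, the primary ring CH2 migrates from boron to the adjacent alkenyl carbon (1,2-metallate shift that makes the ring C–C bond) and anti-elimination of the resulting β-iodoborinate expels boron as dimethyl thexylboronate. The closest known reaction types are the Zweifel cis-olefin synthesis from thexyl(alkyl)(alkenyl)boranes with I2/base and the cyclic hydroboration of dienes with thexylborane, here merged and stretched to a macrocycle with boron as a traceless one-atom tether. Mode of closure: the large ring is closed at boron by intramolecular hydroboration under high dilution (terminal, exo-type addition; strain-free 23-membered ring) and then contracted by one atom to the 22-membered carbocycle in the 1,2-shift. No stereocentre is formed; the Z geometry is fixed by the mechanism (syn-hydroboration to the E-alkenylborane, migration anti to the iodonium, anti-deiodoboration) and the remote (R)-silyloxy centre is not involved. The step needs ring closure to beat oligomerisation (secured by dilution, 1:1 stoichiometry and the flexible diaryl ether hinge between rings A and B), one hydroboration per terminus (secured by the bulk of the thexyl group and the absence of any other B–H-reactive group after silylation of the carbinol), migration of the primary ring carbon rather than the tertiary thexyl group (the usual order for this borane class) and no arene iodination (no free phenol is present and I2 is used near stoichiometry at low temperature).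

**Step 13**
Reactants: 23 protected macrocycle
Product: 25 O-TBS ether of target 26 (three free phenols), via tris(trimethylsilyl) ether 24 (not isolated)
Conditions: TMSOTf (6 equiv), 2,2′-bipyridyl (9 equiv), CH3CN, 0 °C → rt; then H2O, rt
Reagents that add atoms: none
Why: Cleavage of aromatic MOM ethers with silyl triflate/2,2′-bipyridyl, in which each ArO–CH2OMe unit is converted to ArO–SiMe3 with the methoxymethyl fragment trapped on bipyridyl and the aryl silyl ethers are then hydrolysed by water, so no Brønsted acid meets the benzylic C–O bond or the Z-alkene.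

**Step 14**
Reactants: 25 O-TBS ether of target
Product: 26 CNP0316989.2 (target; (R)-carbinol, Z-alkene, three free phenols)
Conditions: TBAF, AcOH, THF, 0 °C → rt
Reagents that add atoms: none
Why: Fluoride-mediated desilylation driven by Si–F bond formation, buffered with acetic acid so the phenols stay protonated, with the benzylic centre never ionised and its (R) configuration retained.

**Compound list**
1 | methyl 4-bromo-3,5-dihydroxybenzoate | COC(=O)c1cc(O)c(Br)c(O)c1 | starting material
2 | methyl 4-bromo-3,5-bis(methoxymethoxy)benzoate | COC(=O)c1cc(OCOC)c(Br)c(OCOC)c1 | intermediate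
3 | 3-bromo-5-iodophenol | Oc1cc(Br)cc(I)c1 | starting material
4 | 1-bromo-3-iodo-5-(methoxymethoxy)benzene | COCOc1cc(Br)cc(I)c1 | intermediate
5 | 5-bromopent-1-ene | C=CCCCBr | starting material
6 | pent-4-en-1-ylzinc bromide (not isolated) | C=CCCC[Zn]Br | intermediate
7 | 1-bromo-3-(methoxymethoxy)-5-(pent-4-en-1-yl)benzene | COCOc1cc(Br)cc(CCCC=C)c1 | intermediate
8 | [3-(methoxymethoxy)-5-(pent-4-en-1-yl)phenyl]lithium (not isolated) | [Li]c1cc(OCOC)cc(CCCC=C)c1 | intermediate
9 | dimethyl [3-(methoxymethoxy)-5-(pent-4-en-1-yl)phenyl]boronate (not isolated) | COB(OC)c1cc(OCOC)cc(CCCC=C)c1 | intermediate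
10 | 3-(methoxymethoxy)-5-(pent-4-en-1-yl)phenol | COCOc1cc(O)cc(CCCC=C)c1 | intermediate
11 | methyl 4-[3-(methoxymethoxy)-5-(pent-4-en-1-yl)phenoxy]-3,5-bis(methoxymethoxy)benzoate | COC(=O)c1cc(OCOC)c(Oc2cc(OCOC)cc(CCCC=C)c2)c(OCOC)c1 | intermediate
12 | N-methoxy-N-methyl-4-[3-(methoxymethoxy)-5-(pent-4-en-1-yl)phenoxy]-3,5-bis(methoxymethoxy)benzamide | CON(C)C(=O)c1cc(OCOC)c(Oc2cc(OCOC)cc(CCCC=C)c2)c(OCOC)c1 | intermediate
13 | ethynyltrimethylsilane | C#C[Si](C)(C)C | starting material
14 | 1,6-dibromohexane | BrCCCCCCBr | starting material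
15 | lithium (trimethylsilyl)acetylide (not isolated) | [Li]C#C[Si](C)(C)C | intermediate
16 | (8-bromooct-1-yn-1-yl)trimethylsilane | C[Si](C)(C)C#CCCCCCCBr | intermediate
17 | [8-(trimethylsilyl)oct-7-yn-1-yl]magnesium bromide (not isolated) | C[Si](C)(C)C#CCCCCCC[Mg]Br | intermediate
18 | 1-{4-[3-(methoxymethoxy)-5-(pent-4-en-1-yl)phenoxy]-3,5-bis(methoxymethoxy)phenyl}-9-(trimethylsilyl)non-8-yn-1-one | C[Si](C)(C)C#CCCCCCCC(=O)c1cc(OCOC)c(Oc2cc(OCOC)cc(CCCC=C)c2)c(OCOC)c1 | intermediate
19 | (1R)-1-{4-[3-(methoxymethoxy)-5-(pent-4-en-1-yl)phenoxy]-3,5-bis(methoxymethoxy)phenyl}-9-(trimethylsilyl)non-8-yn-1-ol | COCOc1cc(cc(OCOC)c1Oc1cc(OCOC)cc(CCCC=C)c1)[C@H](O)CCCCCCC#C[Si](C)(C)C | intermediate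
20 | tert-butyldimethylsilyl ether of 19 (1R) | COCOc1cc(cc(OCOC)c1Oc1cc(OCOC)cc(CCCC=C)c1)[C@H](O[Si](C)(C)C(C)(C)C)CCCCCCC#C[Si](C)(C)C | intermediate
21 | ene–yne: (1R)-1-aryl-non-8-yn-1-ol TBS ether, aryl as in 19 | COCOc1cc(cc(OCOC)c1Oc1cc(OCOC)cc(CCCC=C)c1)[C@H](O[Si](C)(C)C(C)(C)C)CCCCCCC#C | intermediate
22 | B-thexyl boracycle (not isolated): 23-membered ring in which boron bearing 2,3-dimethylbutan-2-yl links the terminal CH2 of the ring A chain to the (E)-CH=CH end of the ring B chain | CC(C)C(C)(C)B1CCCCCc2cc(OCOC)cc(c2)Oc2c(OCOC)cc(cc2OCOC)[C@H](O[Si](C)(C)C(C)(C)C)CCCCCC/C=C/1 | intermediate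
23 | protected macrocycle: target with three phenol MOM ethers and carbinol TBS ether, (R), Z | COCOc1cc2cc(c1)Oc1c(OCOC)cc(cc1OCOC)[C@H](O[Si](C)(C)C(C)(C)C)CCCCCC/C=C\CCCCC2 | intermediate
24 | tris(trimethylsilyl) aryl ether of 25 (not isolated) | C[Si](C)(C)Oc1cc2cc(c1)Oc1c(O[Si](C)(C)C)cc(cc1O[Si](C)(C)C)[C@H](O[Si](C)(C)C(C)(C)C)CCCCCC/C=C\CCCCC2 | intermediate
25 | carbinol TBS ether of the target, (R), Z | Oc1cc2cc(c1)Oc1c(O)cc(cc1O)[C@H](O[Si](C)(C)C(C)(C)C)CCCCCC/C=C\CCCCC2 | intermediate
26 | CNP0316989.2, (R)-carbinol, Z-alkene | Oc1cc2cc(c1)Oc1c(O)cc(cc1O)[C@H](O)CCCCCC/C=C\CCCCC2 | target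

**Step count**
Total step count: 14. Longest linear sequence: 12 steps (steps 2, 3, 4, 5, 6, 8, 9, 10, 11, 12, 13 and 14, from 3).

**Steps most likely to fail**

1. Step 12 (proposed new method). Intermolecular hydroboration may outrun ring closure and give oligomeric boranes, the alkyne terminus may be hydroborated twice, or the thexyl group may migrate in place of the ring carbon during the iodine-triggered shift. The fallback uses known chemistry, sets out from 20 and comes back at 23; it closes the ring at the same bond by acetylide alkylation and makes the Z-alkene afterwards.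
   - 9-BBN in THF should add only to the terminal alkene of 20 (the silylalkyne is inert at room temperature) to give B-alkyl-9-BBN adduct F1 (not isolated).
   - Oxidation in the same flask with NaBO3·4H2O gives primary alcohol F2.
   - K2CO3/MeOH frees the alkyne to give alkynol F3.
   - I2, PPh3 and imidazole in CH2Cl2 give primary iodide F4.
   - Slow addition of F4 to LiN(SiMe3)2 in THF/DMPU at high dilution forms lithium acetylide F5 (not isolated), which should close the ring by intramolecular SN2 to cycloalkyne F6.
   - Lindlar semi-hydrogenation (H2, Pd/CaCO3 poisoned with Pb(OAc)2, quinoline) gives 23.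

2. Step 5. Oxidative addition and C–O bond formation at the doubly ortho-substituted bromide may be too slow, so that conversion stalls or bromine is lost reductively. The fallback reverses the roles of the rings and uses oxidative Chan–Lam coupling at room temperature; it sets out from 7 and 2 and comes back at 11.
   - 7 is taken through 8 and 9 as in step 4 but worked up with aqueous NH4Cl in place of peroxide, to give boronic acid F7.
   - 2 is converted by Miyaura borylation (B2pin2, PdCl2(dppf), KOAc, dioxane, 90 °C) into pinacol boronate F8.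
   - Oxidation of F8 with NaBO3·4H2O in THF/H2O gives phenol F9.
   - Coupling of F7 with F9 under divalent copper (Cu(OAc)2, pyridine, 4 Å molecular sieves, CH2Cl2, air, rt) should give 11.

3. Step 13. The silyl triflate may ionise the benzylic C–O bond (loss of configuration or elimination), or acetal cleavage may stop short at the hindered ring B oxygens. The fallback takes the carbinol out of play during deprotection and resets it at the end under catalyst control; it sets out from 23 and comes back at 26.
   - TBAF in THF gives carbinol F10.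
   - Dess–Martin periodinane in CH2Cl2 gives aryl ketone F11.
   - With no ionisable benzylic C–O bond left, HCl in MeOH at 40 °C removes the three MOM groups to give triphenol ketone F12.
   - Noyori asymmetric transfer hydrogenation (RuCl[(R,R)-TsDPEN](p-cymene), HCO2H/Et3N, rt), which tolerates free phenols and isolated alkenes, should deliver the (R)-carbinol 26.

**Further compounds**
F1 | step 12 | B-alkyl-9-borabicyclo[3.3.1]nonane adduct of 20 (not isolated) | COCOc1cc(cc(OCOC)c1Oc1cc(OCOC)cc(CCCCCB2C3CCCC2CCC3)c1)[C@H](O[Si](C)(C)C(C)(C)C)CCCCCCC#C[Si](C)(C)C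
F2 | step 12 | primary alcohol (5-hydroxypentyl on ring A, silylalkyne kept) | COCOc1cc(cc(OCOC)c1Oc1cc(OCOC)cc(CCCCCO)c1)[C@H](O[Si](C)(C)C(C)(C)C)CCCCCCC#C[Si](C)(C)C
F3 | step 12 | alkynol (terminal alkyne, primary alcohol) | COCOc1cc(cc(OCOC)c1Oc1cc(OCOC)cc(CCCCCO)c1)[C@H](O[Si](C)(C)C(C)(C)C)CCCCCCC#C
F4 | step 12 | primary iodide with terminal alkyne | COCOc1cc(cc(OCOC)c1Oc1cc(OCOC)cc(CCCCCI)c1)[C@H](O[Si](C)(C)C(C)(C)C)CCCCCCC#C
F5 | step 12 | lithium acetylide of F4 (not isolated) | COCOc1cc(cc(OCOC)c1Oc1cc(OCOC)cc(CCCCCI)c1)[C@H](O[Si](C)(C)C(C)(C)C)CCCCCCC#C[Li]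
F6 | step 12 | 22-membered cycloalkyne (alkyne in place of the Z-alkene of 23) | COCOc1cc2cc(c1)Oc1c(OCOC)cc(cc1OCOC)[C@H](O[Si](C)(C)C(C)(C)C)CCCCCCC#CCCCCC2
F7 | step 5 | [3-(methoxymethoxy)-5-(pent-4-en-1-yl)phenyl]boronic acid | OB(O)c1cc(OCOC)cc(CCCC=C)c1
F8 | step 5 | methyl 3,5-bis(methoxymethoxy)-4-(4,4,5,5-tetramethyl-1,3,2-dioxaborolan-2-yl)benzoate | COC(=O)c1cc(OCOC)c(B2OC(C)(C)C(C)(C)O2)c(OCOC)c1
F9 | step 5 | methyl 4-hydroxy-3,5-bis(methoxymethoxy)benzoate | COC(=O)c1cc(OCOC)c(O)c(OCOC)c1
F10 | step 13 | tris-MOM macrocycle with free (R)-carbinol | COCOc1cc2cc(c1)Oc1c(OCOC)cc(cc1OCOC)[C@H](O)CCCCCC/C=C\CCCCC2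
F11 | step 13 | tris-MOM macrocyclic aryl ketone | COCOc1cc2cc(c1)Oc1c(OCOC)cc(cc1OCOC)C(=O)CCCCCC/C=C\CCCCC2
F12 | step 13 | triphenol macrocyclic aryl ketone | Oc1cc2cc(c1)Oc1c(O)cc(cc1O)C(=O)CCCCCC/C=C\CCCCC2
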